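3 questions stood on this flask, and I wanted one reckoning for them.

- east: substrate 0.040 M; catalyst 0.089 mol%; run made earlier
- flask: substrate 0.020 M; catalyst 0.089 mol%; time 20 h

east run (percent of the substrate charged)

| time / h | isomer of the product / % | target / % |
|---|---|---|
| 0.333 | 11.2 | 15.5 |
| 0.667 | 20.6 | 28.0 |
| 1.50 | 33.0 | 41.1 |
| 4.00 | 44.5 | 49.5 |

(readings scatter by 1 percentage point)

* share of isomer of the product in isomer of the product plus target at 5.0 min
* share of isomer of the product in isomer of the product plus target at 80 min
* share of isomer of the product in isomer of the product plus target at 20 h

- the numbers in the tables scatter by 1 percentage point (one standard deviation)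
- on the list of suspects stand: substrate <-> other conformer; substrate + catalyst <-> catalyst + target; catalyst + other conformer -> catalyst + isomer of the product
- no earlier run changes the charge of catalyst; that part of a forecast is a guess

I counted turnovers. At equal loading, c(catalyst) in the flask was half of that in east, so I took each catalysed step as pseudo-first-order with a constant proportional to c(catalyst). I kept a catalyst clock: the flask's time multiplied by c(catalyst) there over c(catalyst) in east, which gave 10.0 h at the latest time.

The middle time mapped to 0.667 h, an east reading with an isomer share of 42.4%. Against that share, isomer read 1.6 percentage points ahead at 1.50 h and 4.7 points ahead at 4.00 h. I read that as target leaking to isomer at about 0.0271 h⁻¹, a rough reading, since both gaps carry the scatter. I ran that leak on to the clock's end, holding target at its last reading and taking the total as the whole charge, and committed to 55.1%.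

The weak link was the early time. Substrate to other conformer has no catalyst in it, so I let it keep real time and expected isomer to start late. From the scatter of the first east reading I sized a lag of about 2.20 min. In the flask that lag gave 29.2%, so I took the middle of that and 42.4%: 35.8%.

The forecast stood at 43%, 45% and 58%, with the words “I lean Curtin-Hammett, with ranges skewed high”. The flask gave 35.2%, 43.3% and 54.5%.

    substrate ⇌ other conformer (K = 0.350, k = 13.0 h⁻¹)
    substrate + catalyst ⇌ catalyst + target (K = 12.5, k = 20200 M⁻¹ h⁻¹)
    catalyst + other conformer → catalyst + isomer of the product (k = 44800 M⁻¹ h⁻¹)

In the flask, substrate and other conformer relaxed by their own step with a half-life of 0.829 min, far shorter than the 0.87 h half-life of other conformer by the catalysed step alone. The first step has no catalyst in it and keeps real time; the second goes by the clock, which stood at 10.0 h at the latest time. A neighbour flask with 0.0050 M of substrate, at the same loading and time, reached a clock of 2.50 h, which lies between the east readings at 1.50 h and 4.00 h, with shares of 44.5% and 47.3%. That neighbour computed to 45.9% at the latest time.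

All runs stem from a simulated flask for an exercise, and the scatter is random.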